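**Retrosynthetic overview**

- The C3–C4 bond of ring C is cut by a retro-hydroacylation. The target opens to an achiral formyl enol ether: the future C4 is a formyl group on ring A ortho to O1, and C2=C3 is a 1,1-disubstituted alkene carrying O1 and ring B.
- Enabling feature: C2 carries both O1 and ring B, and C3 is an unsubstituted CH2 next to the C4 carbonyl. The O1–C2–C3 unit is therefore the hydro form of an aryl enol ether; adding the formyl C–H across C2=C3 (acyl to C3, hydrogen to C2) closes ring C and creates the only stereocentre in one operation.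
- The enol ether comes from a racemic β-bromo ether by E2 loss of HBr. Its O1–C2 bond comes from a Mitsunobu etherification of 2-hydroxy-4,6-dimethoxybenzaldehyde (ring A) with the bromohydrin of 2-bromo-1-(3,4,5-trimethoxyphenyl)ethanone (ring B).
- Ring order: rings A and B are bought; ring C is the only ring formed, in the last step.

Key step: step 4

Assumption: the sense of induction of the chiral rhodium catalyst on this new substrate class has to be fixed in a pilot run; the DTBM-SEGPHOS enantiomer is chosen to deliver the (2S) product.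

**Route**

Step 1
Reactants: 1 2-bromo-1-(3,4,5-trimethoxyphenyl)ethan-1-one
Product: 2 rac-2-bromo-1-(3,4,5-trimethoxyphenyl)ethan-1-ol
Conditions: NaBH4, MeOH/THF, 0 °C; aq. NH4Cl quench
Reagents that add atoms: none
Why: Chemoselective borohydride reduction of the α-bromo ketone at 0 °C should give the bromohydrin, the cold, mildly acidic quench preventing closure to the epoxide; the stereocentre is left racemic on purpose because it is erased in step 3.

Step 2
Reactants: 2 rac-2-bromo-1-(3,4,5-trimethoxyphenyl)ethan-1-ol; 3 2-hydroxy-4,6-dimethoxybenzaldehyde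
Product: 4 rac-2-[2-bromo-1-(3,4,5-trimethoxyphenyl)ethoxy]-4,6-dimethoxybenzaldehyde
Conditions: PPh3, DIAD, THF, 0 °C → rt
Reagents that add atoms: none
Why: Mitsunobu etherification, in which the acidic ortho-formyl phenol should displace the oxyphosphonium ion of the secondary benzylic alcohol by SN2 (the β-bromine disfavours ionisation), forming the O1–C2 bond with a configuration that does not matter because C2 becomes sp2 in step 3.

Step 3
Reactants: 4 rac-2-[2-bromo-1-(3,4,5-trimethoxyphenyl)ethoxy]-4,6-dimethoxybenzaldehyde
Product: 5 2,4-dimethoxy-6-{[1-(3,4,5-trimethoxyphenyl)ethenyl]oxy}benzaldehyde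
Conditions: KOtBu, THF, 0 °C → rt; pH 7 buffer work-up; chromatography on Et3N-treated SiO2
Reagents that add atoms: none
Why: E2 dehydrobromination, in which the only β-hydrogen of the primary bromide is the benzylic, oxygen-bearing C–H, so that tert-butoxide can only give the 1,1-disubstituted aryl enol ether, while the hindered, electron-rich, non-enolisable aldehyde should resist alkoxide addition at 0 °C.

Step 4
Reactants: 5 2,4-dimethoxy-6-{[1-(3,4,5-trimethoxyphenyl)ethenyl]oxy}benzaldehyde
Product: 6 (2S)-5,7-dimethoxy-2-(3,4,5-trimethoxyphenyl)-2,3-dihydro-4H-chromen-4-one (CNP0348225.1)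
Conditions: [Rh(cod)Cl]2 (2.5 mol%), DTBM-SEGPHOS (5.5 mol%, the enantiomer found in the pilot run to give 6), NaB[3,5-(CF3)2C6H3]4 (5 mol%), 4 Å MS, 1,4-dioxane, 60–100 °C
Reagents that add atoms: none
Why: Proposed new method: the cationic bisphosphine complex of monovalent rhodium should bind the formyl group and the C2=C3 enol ether alkene of 5, add the formyl C–H oxidatively to give an acyl hydride of trivalent rhodium, insert the alkene into Rh–H with the hydride delivered to C2, and form the C3–C4 bond by acyl–alkyl reductive elimination from the seven-membered rhodacycle. The closest known reaction type is the rhodium-catalysed enantioselective endo-hydroacylation of 1,1-disubstituted alkenes held ortho to an aryl aldehyde (3-substituted indanones and tetralones, N-vinyl heteroaryl aldehydes), extended here to an aryl enol ether as the alkene. Ring C is closed in the 6-endo-trig mode. The C2 stereocentre is set in the hydride insertion, where the chiral bisphosphine differentiates the two faces of the 1,1-disubstituted alkene; the product is formed under neutral conditions, so the base-labile flavanone centre should not be scrambled afterwards. The step needs 6-endo over 5-exo closure and hydroacylation over decarbonylation: the first should be secured by the 1,1-disubstitution (the exo path would need a tertiary alkyl–rhodium bond and a quaternary carbon), the second by the chelating alkene and the two ortho oxygens of ring A, which keep the acyl hydride coordinatively saturated.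

**Compound list**

1 | 2-bromo-1-(3,4,5-trimethoxyphenyl)ethan-1-one | COc1cc(cc(OC)c1OC)C(=O)CBr | starting material
2 | rac-2-bromo-1-(3,4,5-trimethoxyphenyl)ethan-1-ol | COc1cc(cc(OC)c1OC)C(O)CBr | intermediate
3 | 2-hydroxy-4,6-dimethoxybenzaldehyde | COc1cc(O)c(C=O)c(OC)c1 | starting material
4 | rac-2-[2-bromo-1-(3,4,5-trimethoxyphenyl)ethoxy]-4,6-dimethoxybenzaldehyde | COc1cc(OC)c(C=O)c(OC(CBr)c2cc(OC)c(OC)c(OC)c2)c1 | intermediate
5 | 2,4-dimethoxy-6-{[1-(3,4,5-trimethoxyphenyl)ethenyl]oxy}benzaldehyde | COc1cc(OC)c(C=O)c(OC(=C)c2cc(OC)c(OC)c(OC)c2)c1 | intermediate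
6 | (2S)-5,7-dimethoxy-2-(3,4,5-trimethoxyphenyl)-2,3-dihydro-4H-chromen-4-one | COc1cc(OC)c2c(c1)O[C@H](c1cc(OC)c(OC)c(OC)c1)CC2=O | target

**Step count and risks**

Total step count: 4. Longest linear sequence: 4 steps (1 → 2 → 4 → 5 → 6); phenol 3 enters in step 2.

Steps most likely to fail:

1. Step 4 (proposed new method). The acyl rhodium hydride may lose carbon monoxide, the ring may close 5-exo instead of 6-endo, the alkyl rhodium intermediate may undergo β-aryloxy elimination, or the alkene faces may be poorly differentiated. The fallback uses known chemistry, forms the same C3–C4 bond, sets out from bromoketone 1 (with phenol 3) and comes back at 6. Bromoketone 1 would be reduced with (S)-2-methyl-CBS-oxazaborolidine and BH3·SMe2 (THF, 0 °C) to (S)-2-bromo-1-(3,4,5-trimethoxyphenyl)ethan-1-ol F1. Mitsunobu etherification of F1 with phenol 3 (PPh3, DIAD, THF) should proceed with inversion to give (R)-2-[2-bromo-1-(3,4,5-trimethoxyphenyl)ethoxy]-4,6-dimethoxybenzaldehyde F2. The formyl group would then be masked with propane-1,3-dithiol and catalytic BF3·OEt2 (CH2Cl2, −20 °C) as (R)-2-{2-[2-bromo-1-(3,4,5-trimethoxyphenyl)ethoxy]-4,6-dimethoxyphenyl}-1,3-dithiane F3. Deprotonation of the dithiane C–H with LiN(i-Pr)2 (THF, −78 °C → 0 °C) and intramolecular 6-exo-tet alkylation of this acyl anion equivalent at the CH2Br carbon (Corey–Seebach) should give (2S)-5,7-dimethoxy-2-(3,4,5-trimethoxyphenyl)spiro[chromane-4,2'-[1,3]dithiane] F4. Removal of the dithiane with MeI and CaCO3 in aqueous MeCN should give 6. In this variant the stereocentre is set by the CBS reduction, inverted once in the Mitsunobu step, and never exposed to base as a β-aryloxy ketone.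

2. Step 3. The alkoxide may attack the formyl group, the E2 elimination may be slow, or the acid-labile enol ether may be hydrolysed during isolation. The fallback sets out from bromide 4 and comes back at 5. Displacement of the bromide with preformed PhSeNa (from PhSeSePh and NaBH4, no excess hydride; EtOH/THF, 0 °C) should give 2,4-dimethoxy-6-[2-(phenylselanyl)-1-(3,4,5-trimethoxyphenyl)ethoxy]benzaldehyde F5. Oxidation with NaIO4/NaHCO3 (MeOH/H2O) should give 2,4-dimethoxy-6-[2-(benzeneseleninyl)-1-(3,4,5-trimethoxyphenyl)ethoxy]benzaldehyde F6. Warming F6 in toluene with i-Pr2NH should bring about syn-elimination toward the only β-hydrogen and give 5 without strong base.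

3. Step 2. The hydrogen-bonded, hindered phenol may fail to displace the oxyphosphonium ion, so that elimination or alkylation of the hydrazide takes over. The fallback sets out from phenol 3 and comes back at 5, bypassing 4. Purchased 1-(3,4,5-trimethoxyphenyl)ethan-1-one (CC(=O)c1cc(OC)c(OC)c(OC)c1) would be converted with KN(SiMe3)2 and PhNTf2 (THF, −78 °C) into 1-(3,4,5-trimethoxyphenyl)ethenyl trifluoromethanesulfonate F7. C–O coupling of F7 with phenol 3 under zerovalent palladium catalysis (Pd2(dba)3, 2-(di-tert-butylphosphino)biphenyl, K3PO4, toluene, 80–100 °C; the known coupling of enol triflates with phenols) should give enol ether 5 directly.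

**Further compounds**

F1 | step 4 | (S)-2-bromo-1-(3,4,5-trimethoxyphenyl)ethan-1-ol | O[C@H](CBr)c1cc(OC)c(OC)c(OC)c1
F2 | step 4 | (R)-2-[2-bromo-1-(3,4,5-trimethoxyphenyl)ethoxy]-4,6-dimethoxybenzaldehyde | COc1cc(OC)c(C=O)c(O[C@@H](CBr)c2cc(OC)c(OC)c(OC)c2)c1
F3 | step 4 | (R)-2-{2-[2-bromo-1-(3,4,5-trimethoxyphenyl)ethoxy]-4,6-dimethoxyphenyl}-1,3-dithiane | COc1cc(OC)c(C2SCCCS2)c(O[C@@H](CBr)c2cc(OC)c(OC)c(OC)c2)c1
F4 | step 4 | (2S)-5,7-dimethoxy-2-(3,4,5-trimethoxyphenyl)spiro[chromane-4,2'-[1,3]dithiane] | COc1cc(OC)c2c(c1)O[C@H](c1cc(OC)c(OC)c(OC)c1)CC21SCCCS1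
F5 | step 3 | 2,4-dimethoxy-6-[2-(phenylselanyl)-1-(3,4,5-trimethoxyphenyl)ethoxy]benzaldehyde | COc1cc(OC)c(C=O)c(OC(C[Se]c2ccccc2)c2cc(OC)c(OC)c(OC)c2)c1
F6 | step 3 | 2,4-dimethoxy-6-[2-(benzeneseleninyl)-1-(3,4,5-trimethoxyphenyl)ethoxy]benzaldehyde | COc1cc(OC)c(C=O)c(OC(C[Se](=O)c2ccccc2)c2cc(OC)c(OC)c(OC)c2)c1
F7 | step 2 | 1-(3,4,5-trimethoxyphenyl)ethenyl trifluoromethanesulfonate | COc1cc(cc(OC)c1OC)C(=C)OS(=O)(=O)C(F)(F)F
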